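**Plan**
- Retrosynthesis: the MOM group and a temporary oxygen on C2 come off last. Ring C is then cut at O1–C2 and C3–C4 together, giving an ortho-quinone methide of ring A (O1=C8a–C4a=C4) and the ring B arylacetaldehyde (C2–C3).
- Enabling feature: O1–C8a–C4a–C4 of ring A is an o-hydroxybenzyl unit, and ring A is the mirror-symmetric 2,6-dihydroxy-4-methoxybenzaldehyde plus one carbon between an OH and the OMe. Both OH groups are equivalent, so C8-CHO, C7-OH and C5-OMe arise without any regiochemical decision.
- Forward order: ring B is built from 3-methoxyphenol by two directed lithiations (prenyl, then hydroxyethyl) and oxidised to the arylacetaldehyde. Ring A is converted into a sulfonylmethyl quinone methide precursor. The two halves are then joined and ring C closed in one operation (C3–C4 and O1–C2).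
- Stereochemistry: the single stereocenter C3 (R) is set in that operation by an (R)-diarylprolinol silyl ether acting through its enamine.
- Helper removal: C2 enters at the aldehyde oxidation level (lactol) and is brought to CH2 by OH→SPh exchange and stannane reduction. This neutral radical path is chosen because the electron-rich ring A aldehyde, the MOM acetal and the prenyl group are not expected to tolerate ionic hydrogenation.

Key step: step 6

Remark: 2,6-dihydroxy-4-methoxybenzaldehyde (8) is taken as a purchasable compound; 13 and 14 are expected as mixtures of C2 epimers, which is immaterial because C2 ends as CH2.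

**Step 1**
Reactants: 1 3-methoxyphenol
Product: 2 1-methoxy-3-(methoxymethoxy)benzene
Conditions: MOMCl, iPr2NEt, CH2Cl2, 0 °C to rt
Reagents that add atoms: chloromethyl methyl ether (MOMCl), COCCl
Why: Base-mediated O-alkylation of the phenol (Williamson-type MOM protection) should give the acetal that masks the future 2'-OH and acts as the stronger directing group in both lithiations.

**Step 2**
Reactants: 2 1-methoxy-3-(methoxymethoxy)benzene
Product: 4 1-methoxy-3-(methoxymethoxy)-2-(3-methylbut-2-en-1-yl)benzene, via aryllithium 3 (not isolated)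
Conditions: n-BuLi, THF, 0 °C; then CuI (10 mol%), prenyl bromide, −78 °C to rt
Reagents that add atoms: 1-bromo-3-methylbut-2-ene (prenyl bromide), CC(C)=CCBr
Why: Directed ortho-metalation occurs at the carbon flanked by both oxygen directing groups, and copper-assisted SN2 alkylation of the aryllithium with the allylic bromide should place the prenyl group between OMe and OMOM (future C3').

**Step 3**
Reactants: 4 1-methoxy-3-(methoxymethoxy)-2-(3-methylbut-2-en-1-yl)benzene
Product: 6 2-[4-methoxy-2-(methoxymethoxy)-3-(3-methylbut-2-en-1-yl)phenyl]ethan-1-ol, via aryllithium 5 (not isolated)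
Conditions: n-BuLi, TMEDA, THF, −20 to 0 °C; then ethylene oxide, −78 °C to rt; then H2O
Reagents that add atoms: ethylene oxide (oxirane), C1CO1
Why: A second directed ortho-metalation should take place at the only remaining position next to the stronger OCH2OMe director, and ring-opening of ethylene oxide by the aryllithium adds the two carbons that become C3 and C2.

**Step 4**
Reactants: 6 2-[4-methoxy-2-(methoxymethoxy)-3-(3-methylbut-2-en-1-yl)phenyl]ethan-1-ol
Product: 7 2-[4-methoxy-2-(methoxymethoxy)-3-(3-methylbut-2-en-1-yl)phenyl]acetaldehyde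
Conditions: Dess–Martin periodinane, CH2Cl2, 0 °C to rt; used at once
Reagents that add atoms: none
Why: Dess–Martin oxidation stops at the aldehyde under near-neutral conditions that should leave the MOM acetal and the prenyl double bond untouched; the enolisable arylacetaldehyde is not stored.

**Step 5**
Reactants: 8 2,6-dihydroxy-4-methoxybenzaldehyde
Product: 9 2,6-dihydroxy-4-methoxy-3-[(4-methylbenzenesulfonyl)methyl]benzaldehyde
Conditions: (CH2O)n (1 equiv), TolSO2Na, HCO2H/H2O, rt
Reagents that add atoms: paraformaldehyde (as formaldehyde), C=O; sodium 4-methylbenzenesulfinate, Cc1ccc(cc1)S(=O)[O-].[Na+]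
Why: Three-component Mannich-type sulfonylmethylation: electrophilic hydroxymethylation of the phloroglucinol-type ring at C3 (identical to C5 by symmetry) and capture of the resulting benzylic cation or quinone methide by sulfinate sulfur should give a bench-stable quinone methide precursor.

**Step 6**
Reactants: 9 2,6-dihydroxy-4-methoxy-3-[(4-methylbenzenesulfonyl)methyl]benzaldehyde; 7 2-[4-methoxy-2-(methoxymethoxy)-3-(3-methylbut-2-en-1-yl)phenyl]acetaldehyde
Product: 13 (2RS,3R)-2,7-dihydroxy-5-methoxy-3-[4-methoxy-2-(methoxymethoxy)-3-(3-methylbut-2-en-1-yl)phenyl]-3,4-dihydro-2H-chromene-8-carbaldehyde, via ortho-quinone methide 10 (not isolated), via enamine 11 (not isolated), via aminal 12 (not isolated)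
Conditions: (R)-α,α-diphenylprolinol trimethylsilyl ether (20 mol%), 7 (1.5 equiv), NaHCO3, CH2Cl2/H2O, 0 °C to rt
Reagents that add atoms: water, O
Why: NaHCO3 deprotonates 9 and 1,4-elimination of sulfinate gives ortho-quinone methide 10 (heterodiene O1=C8a–C4a=C4), while 7 and the amine form the (E)-enamine 11, whose β-carbon (future C3) adds to C4 and whose iminium carbon (future C2) is captured by O1 to give aminal 12; hydrolysis returns the catalyst and leaves lactol 13. The closest known reaction type is the secondary-amine-catalysed formal oxa-[4+2] (Michael addition/hemiacetalisation) of enolisable aldehydes with ortho-quinone methides generated in situ from 2-(sulfonylmethyl)phenols. Ring C is closed either as an inverse-electron-demand hetero-Diels–Alder reaction or, stepwise, by 6-exo-trig attack of the phenoxide O1 on the iminium carbon. C3 is set under catalyst control: the CPh2(OSiMe3) group shields one face of the s-trans enamine so that C4 adds to the open face, which for the (R)-catalyst should give (3R); C2 forms as an epimeric mixture and later becomes CH2. Regiochemistry is fixed by polarity (the enamine β-carbon is the nucleophile, C4 the only electrophilic terminus, O1 the only oxygen ortho to C4; the para-quinone methide tautomer through the C7 oxygen leads to the same product), and the symmetry of 8 means no other ring A isomer can arise. Chemoselectivity rests on the ring A aldehyde being a hydrogen-bonded vinylogous acid that does not compete with 10 as an electrophile, and on the product staying closed as the lactol, which protects the C3–H.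

**Step 7**
Reactants: 13 (2RS,3R)-2,7-dihydroxy-5-methoxy-3-[4-methoxy-2-(methoxymethoxy)-3-(3-methylbut-2-en-1-yl)phenyl]-3,4-dihydro-2H-chromene-8-carbaldehyde
Product: 14 (2RS,3R)-7-hydroxy-5-methoxy-3-[4-methoxy-2-(methoxymethoxy)-3-(3-methylbut-2-en-1-yl)phenyl]-2-(phenylsulfanyl)-3,4-dihydro-2H-chromene-8-carbaldehyde
Conditions: PhSSPh, Bu3P, THF, 0 °C to rt
Reagents that add atoms: diphenyl disulfide, c1ccc(cc1)SSc1ccccc1
Why: Phosphine–disulfide redox condensation activates the anomeric OH as an oxyphosphonium ion that thiolate displaces, so the C2 oxygen helper is exchanged for a radical leaving group under neutral conditions with the O1–C2 bond, the aldehyde and the MOM acetal intact.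

**Step 8**
Reactants: 14 (2RS,3R)-7-hydroxy-5-methoxy-3-[4-methoxy-2-(methoxymethoxy)-3-(3-methylbut-2-en-1-yl)phenyl]-2-(phenylsulfanyl)-3,4-dihydro-2H-chromene-8-carbaldehyde
Product: 15 (3R)-7-hydroxy-5-methoxy-3-[4-methoxy-2-(methoxymethoxy)-3-(3-methylbut-2-en-1-yl)phenyl]-3,4-dihydro-2H-chromene-8-carbaldehyde
Conditions: Ph3SnH, AIBN (cat.), toluene (degassed), 100 °C
Reagents that add atoms: none
Why: Radical chain desulfurisation: the Ph3Sn radical abstracts the phenylthio group and the O1-stabilised C2 radical takes hydrogen from Ph3SnH, which should give the CH2 group without acid or hydride and therefore without touching the ring A aldehyde, the MOM acetal, the prenyl group or C3.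

**Step 9**
Reactants: 15 (3R)-7-hydroxy-5-methoxy-3-[4-methoxy-2-(methoxymethoxy)-3-(3-methylbut-2-en-1-yl)phenyl]-3,4-dihydro-2H-chromene-8-carbaldehyde
Product: 16 (3R)-7-hydroxy-3-[2-hydroxy-4-methoxy-3-(3-methylbut-2-en-1-yl)phenyl]-5-methoxy-3,4-dihydro-2H-chromene-8-carbaldehyde
Conditions: 3 M HCl, MeOH, 40 °C
Reagents that add atoms: none
Why: Acid-catalysed transacetalisation to methanol (MOM cleavage) should free the 2'-OH, and the mild temperature is chosen to avoid acid-catalysed addition of that phenol to the prenyl double bond.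

**Compound list**
1 | 3-methoxyphenol | COc1cccc(O)c1 | starting material
2 | 1-methoxy-3-(methoxymethoxy)benzene | COCOc1cccc(OC)c1 | intermediate
3 | [2-methoxy-6-(methoxymethoxy)phenyl]lithium | [Li]c1c(OC)cccc1OCOC | intermediate
4 | 1-methoxy-3-(methoxymethoxy)-2-(3-methylbut-2-en-1-yl)benzene | COCOc1cccc(OC)c1CC=C(C)C | intermediate
5 | [4-methoxy-2-(methoxymethoxy)-3-(3-methylbut-2-en-1-yl)phenyl]lithium | [Li]c1ccc(OC)c(CC=C(C)C)c1OCOC | intermediate
6 | 2-[4-methoxy-2-(methoxymethoxy)-3-(3-methylbut-2-en-1-yl)phenyl]ethan-1-ol | OCCc1ccc(OC)c(CC=C(C)C)c1OCOC | intermediate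
7 | 2-[4-methoxy-2-(methoxymethoxy)-3-(3-methylbut-2-en-1-yl)phenyl]acetaldehyde | O=CCc1ccc(OC)c(CC=C(C)C)c1OCOC | intermediate
8 | 2,6-dihydroxy-4-methoxybenzaldehyde | COc1cc(O)c(C=O)c(O)c1 | starting material
9 | 2,6-dihydroxy-4-methoxy-3-[(4-methylbenzenesulfonyl)methyl]benzaldehyde | COc1cc(O)c(C=O)c(O)c1CS(=O)(=O)c1ccc(C)cc1 | intermediate
10 | 2-hydroxy-4-methoxy-5-methylidene-6-oxocyclohexa-1,3-diene-1-carbaldehyde (ortho-quinone methide) | C=C1C(OC)=CC(O)=C(C=O)C1=O | intermediate
11 | (2R)-2-[diphenyl(trimethylsilyloxy)methyl]-1-{(E)-2-[4-methoxy-2-(methoxymethoxy)-3-(3-methylbut-2-en-1-yl)phenyl]ethenyl}pyrrolidine (enamine) | C[Si](C)(C)OC(c1ccccc1)(c1ccccc1)[C@H]1CCCN1/C=C/c1ccc(OC)c(CC=C(C)C)c1OCOC | intermediate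
12 | (2RS,3R)-2-{(2R)-2-[diphenyl(trimethylsilyloxy)methyl]pyrrolidin-1-yl}-7-hydroxy-5-methoxy-3-[4-methoxy-2-(methoxymethoxy)-3-(3-methylbut-2-en-1-yl)phenyl]-3,4-dihydro-2H-chromene-8-carbaldehyde (aminal) | COc1ccc([C@@H]2C(N4CCC[C@@H]4C(c5ccccc5)(c6ccccc6)O[Si](C)(C)C)Oc3c(C=O)c(O)cc(OC)c3C2)c(OCOC)c1CC=C(C)C | intermediate
13 | (2RS,3R)-2,7-dihydroxy-5-methoxy-3-[4-methoxy-2-(methoxymethoxy)-3-(3-methylbut-2-en-1-yl)phenyl]-3,4-dihydro-2H-chromene-8-carbaldehyde (lactol) | COc1ccc([C@@H]2C(O)Oc3c(C=O)c(O)cc(OC)c3C2)c(OCOC)c1CC=C(C)C | intermediate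
14 | (2RS,3R)-7-hydroxy-5-methoxy-3-[4-methoxy-2-(methoxymethoxy)-3-(3-methylbut-2-en-1-yl)phenyl]-2-(phenylsulfanyl)-3,4-dihydro-2H-chromene-8-carbaldehyde | COc1ccc([C@@H]2C(Sc4ccccc4)Oc3c(C=O)c(O)cc(OC)c3C2)c(OCOC)c1CC=C(C)C | intermediate
15 | (3R)-7-hydroxy-5-methoxy-3-[4-methoxy-2-(methoxymethoxy)-3-(3-methylbut-2-en-1-yl)phenyl]-3,4-dihydro-2H-chromene-8-carbaldehyde | COc1ccc([C@@H]2COc3c(C=O)c(O)cc(OC)c3C2)c(OCOC)c1CC=C(C)C | intermediate
16 | (3R)-7-hydroxy-3-[2-hydroxy-4-methoxy-3-(3-methylbut-2-en-1-yl)phenyl]-5-methoxy-3,4-dihydro-2H-chromene-8-carbaldehyde | COc1ccc([C@@H]2COc3c(C=O)c(O)cc(OC)c3C2)c(O)c1CC=C(C)C | target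

**Step count**
Total: 9 steps. Longest linear sequence: 8 steps (steps 1–4, then 6–9).

**Steps most likely to fail, with fallbacks**

Step 6. The enantiopurity at C3 may erode, either through poor facial discrimination on the aryl-conjugated enamine or through base-promoted enolisation of the ring-open α-aryl aldehyde form of the lactol. The quinone methide may also be consumed by a second ring A molecule. Fallback (resolution in place of asymmetric catalysis): 9 and 7 are joined with pyrrolidine as achiral catalyst under otherwise the same base conditions to give the racemic lactol rac-2,7-dihydroxy-5-methoxy-3-[4-methoxy-2-(methoxymethoxy)-3-(3-methylbut-2-en-1-yl)phenyl]-3,4-dihydro-2H-chromene-8-carbaldehyde F1. Under the conditions of step 7 this should give the racemic phenylthio acetal rac-7-hydroxy-5-methoxy-3-[4-methoxy-2-(methoxymethoxy)-3-(3-methylbut-2-en-1-yl)phenyl]-2-(phenylsulfanyl)-3,4-dihydro-2H-chromene-8-carbaldehyde F2. Under the conditions of step 8 this should in turn give the racemic MOM-protected isoflavan rac-7-hydroxy-5-methoxy-3-[4-methoxy-2-(methoxymethoxy)-3-(3-methylbut-2-en-1-yl)phenyl]-3,4-dihydro-2H-chromene-8-carbaldehyde F3. F3 has no acidic hydrogen at C3 and is resolved by preparative chromatography on a chiral stationary phase. The unwanted enantiomer (3S)-7-hydroxy-5-methoxy-3-[4-methoxy-2-(methoxymethoxy)-3-(3-methylbut-2-en-1-yl)phenyl]-3,4-dihydro-2H-chromene-8-carbaldehyde F4 is set aside, and the (3R)-enantiomer is 15. The fallback sets out from 9 and 7 and returns to the route at 15.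

Step 7. The lactol may open to the hydroxy aldehyde under the phosphine/thiolate conditions, giving incomplete exchange or epimerisation. In the stannane step that follows, the ring A aldehyde may be partly reduced. Fallback (open the lactol reductively and re-close by etherification): 13 is treated with NaBH(OAc)3 in THF/AcOH. This should reduce the aliphatic aldehyde in equilibrium with the lactol while leaving the chelated, electron-rich ring A aldehyde, giving the diol 2,6-dihydroxy-3-{(2R)-3-hydroxy-2-[4-methoxy-2-(methoxymethoxy)-3-(3-methylbut-2-en-1-yl)phenyl]propyl}-4-methoxybenzaldehyde F5. An intramolecular Mitsunobu reaction of F5 with PPh3 and DIAD in THF at 0 °C then forms O1–C2 by displacement at the primary carbon and gives 15. The fallback sets out from 13 and returns at 15, bypassing steps 7 and 8.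

Step 5. The ring may react twice (a second sulfonylmethyl group at the equivalent C5), or the benzylic cation may be captured by another arene to give a diarylmethane. Fallback (stepwise aminomethylation and exchange): a Mannich reaction of 8 with dimethylmethyleneiminium iodide in CH2Cl2 gives the Mannich base 3-[(dimethylamino)methyl]-2,6-dihydroxy-4-methoxybenzaldehyde F6. The protonated amine should deactivate the ring against a second substitution. Heating F6 with TolSO2Na in AcOH exchanges dimethylamine for sulfinate through the quinone methide and gives 9. The fallback sets out from 8 and returns at 9.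

**Further compounds**
F1 | step 6 | rac-2,7-dihydroxy-5-methoxy-3-[4-methoxy-2-(methoxymethoxy)-3-(3-methylbut-2-en-1-yl)phenyl]-3,4-dihydro-2H-chromene-8-carbaldehyde | COc1ccc(C2C(O)Oc3c(C=O)c(O)cc(OC)c3C2)c(OCOC)c1CC=C(C)C
F2 | step 6 | rac-7-hydroxy-5-methoxy-3-[4-methoxy-2-(methoxymethoxy)-3-(3-methylbut-2-en-1-yl)phenyl]-2-(phenylsulfanyl)-3,4-dihydro-2H-chromene-8-carbaldehyde | COc1ccc(C2C(Sc4ccccc4)Oc3c(C=O)c(O)cc(OC)c3C2)c(OCOC)c1CC=C(C)C
F3 | step 6 | rac-7-hydroxy-5-methoxy-3-[4-methoxy-2-(methoxymethoxy)-3-(3-methylbut-2-en-1-yl)phenyl]-3,4-dihydro-2H-chromene-8-carbaldehyde | COc1ccc(C2COc3c(C=O)c(O)cc(OC)c3C2)c(OCOC)c1CC=C(C)C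
F4 | step 6 | (3S)-7-hydroxy-5-methoxy-3-[4-methoxy-2-(methoxymethoxy)-3-(3-methylbut-2-en-1-yl)phenyl]-3,4-dihydro-2H-chromene-8-carbaldehyde | COc1ccc([C@H]2COc3c(C=O)c(O)cc(OC)c3C2)c(OCOC)c1CC=C(C)C
F5 | step 7 | 2,6-dihydroxy-3-{(2R)-3-hydroxy-2-[4-methoxy-2-(methoxymethoxy)-3-(3-methylbut-2-en-1-yl)phenyl]propyl}-4-methoxybenzaldehyde | COc1ccc([C@H](CO)Cc2c(OC)cc(O)c(C=O)c2O)c(OCOC)c1CC=C(C)C
F6 | step 5 | 3-[(dimethylamino)methyl]-2,6-dihydroxy-4-methoxybenzaldehyde | COc1cc(O)c(C=O)c(O)c1CN(C)C
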